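## Structural features

The target is one cyclohexene ring. The numbering used throughout is: C1 = fully substituted carbinol carbon (OH and the exocyclic C7H2–OBz), C2 = CH–OH, C3 = CH–OBz, C4=C5 = ring alkene, C6 = CH–OBz.

The four stereocentres C6, C1, C2 and C3 are contiguous, (1R,2S,3R,6R). Their oxygens alternate from face to face: O1 and O3 lie on one face, O2 and O6 on the other. C7 is therefore cis to O2 and O6, and the tertiary hydroxyl is trans to both oxygenated neighbours.

Both secondary benzoates are allylic and can ionise or react by SN2′. The free 1,2-diol sits beside three esters, so acyl migration under base is a risk, and loss of two oxygen substituents would aromatise the ring.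

The real difficulty is C1. It is a quaternary oxygenated centre between two oxygenated stereocentres, in a trans 1,2-diol that no syn-dihydroxylation of a C1=C2 alkene can give. In addition, O1 and O2 (free) must be told apart from O3, O6 and O7 (benzoylated).

The key step exploits the chain C7–C1–C6–C5=C4. With C7 at the carboxyl level this chain is a pent-4-enoic acid, the retron of a [3,3] ester-enolate shift.

Undoing that shift means cutting C1–C6, joining a carboxyl oxygen of C7 to C4, and moving the alkene to C5=C6. The carbocycle then becomes a pyranone ring O–C7–C1–C2–C3–C4, which is an aldono-1,5-lactone. In it C2, C3 and C4 have the configuration of C-4, C-3 and C-2 of D-glucose, C7 is glucose C-6 and C1 is glucose C-5.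

The route in one sentence: the carbocycle, C1 and C6 arise together from the Ireland–Claisen ring contraction of the silyl ketene acetal of a D-glucose-derived δ-lactone that carries an (E)-2-borylvinyl group at C4.

## Logic of the disconnections

**15 ⇒ 14.** The two O–CH2 acetal bonds on O1 and O2 are restored. The five oxygens must fall into two classes, and O1/O2 are the pair that stays free. The gain is that benzoylation needs no regioselectivity. The demand is that the last step frees a tertiary and a secondary hydroxyl under acid without moving or ionising a benzoate.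

**14 ⇒ 13 ⇒ 12.** The three acyl C–O bonds at O3, O6 and O7 are cut, and one step further back the arylmethyl ether on O3 is restored. All benzoates enter in one operation on one triol. The demand is an oxidative ether cleavage that spares the ring alkene and the allylic alcohols.

**12 ⇒ 11 ⇒ 10.** C7 is raised from CH2OH to the carboxyl level, and the C6–O bond is exchanged for C6–B. This uncovers the pent-4-enoic acid retron and makes C6 a carbon whose configuration comes from an alkene geometry. The demand is a C–B oxidation with retention and a hydride reduction of a hindered acid.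

**10 ⇒ 9 ⇒ 8 (key).** C1–C6 is cut, the carboxyl oxygen is joined to C4, and the alkene moves from C4=C5 to C5=C6.
- Reason: this one operation removes the carbocycle, the quaternary centre C1 and the stereocentre C6.
- Gain: 8 has only sugar-type secondary stereocentres (C2, C3, C4) and an E alkene. C1 is still stereogenic in 8, but its configuration is irrelevant because it is planarised in 9.
- Demand: clean O-silylation of an α,β-dialkoxy lactone enolate, and a boat-shaped [3,3] transition state.
- One-sentence form: Ireland–Claisen ring contraction of 9, made from 8.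

**8 ⇒ 7.** C6–B is cut. A terminal alkyne is the simplest source of an E-configured alkenylboron unit. The demand is syn, terminal-selective hydroboration in the presence of a lactone.

**7 ⇒ 6 ⇒ 5 ⇒ 4.** The acetal bonds on O1/O2 are cut, then the ring bond O–C7, and C7 is lowered to the alcohol level. This gives an open-chain polyol. The demand is oxidation of the primary alcohol only. Ring closure can reach only the C4 hydroxyl, because O3 is blocked.

**4 ⇒ 3.** C5≡C6 is cut, so C6 is the only skeletal carbon that is not a sugar carbon. This gives a hexose hemiacetal. The demand is a one-carbon homologation that does not enolise the aldehyde next to C4.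

**3 ⇒ 2 ⇒ 1.** The O3–CH2Ar bond is cut after the two acetonides are restored. In 1 the oxygen that becomes O3 is the only free hydroxyl, so the differentiation that directs lactonisation and later benzoylation costs one alkylation.

## Other disconnections considered

**Alternative 1:** (the first that comes to mind) cut C4=C5. The forward key step is ring-closing metathesis of the acyclic diene A1 with the second-generation Grubbs catalyst.
- The closure is reliable but creates no stereocentre.
- All four contiguous centres, including quaternary C1, would have to be built in the open chain by separate carbonyl additions, each with its own diastereocontrol.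
- The alternating (ido-like) oxygen pattern of A1 is not found in a cheap hexose.
- The chosen plan makes the ring, C1 and C6 in one event and takes C2 and C3 unchanged from glucose.

**Alternative 2:** cut C1–C7 and use the hidden C2 symmetry of the ring without its branch.
- In the C2-symmetric diol A2 both hydroxyls are equivalent, so mono-oxidation can give only the hydroxy ketone A3.
- The forward key step is axial methylene transfer from dimethylsulfonium methylide to A3, giving spiro-epoxide A4, which benzoate would open at C7.
- In A3, H6 is both α to the carbonyl and allylic, and the C3 benzoate is a vinylogous β-leaving group. Any basic carbon nucleophile invites enolisation, loss of benzoate and aromatisation.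
- The step sets one stereocentre only, and enantiopure A2 still needs a resolution or an asymmetric catalytic step.

**Alternative 3:** (biomimetic) cut C3–O and C6–O. The forward key step is double SN2 opening of the anti-diepoxide A5 by benzoate at both allylic termini. Inversion at C3 and C6 gives the all-trans pattern directly.
- A5 has the same four stereocentres as the target, so the step simplifies little.
- Access to A5 runs through arene-oxide-level intermediates, which lose configuration by oxepine valence tautomerism.
- The vinyl epoxides offer SN2′ paths, and under acid opening at tertiary C1, as competitors.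

Key step: step 7

Remark: target numbers C1–C7 are used for all compounds from 4 onwards (C7, C1, C2, C3, C4, C5 = glucose C-6, C-5, C-4, C-3, C-2, C-1; C6 = added carbon). Compounds 3, 5 and F8 are anomeric mixtures, so their SMILES leave that centre open.

## Steps

Step 1
Reactants: 1 1,2:5,6-di-O-isopropylidene-α-D-glucofuranose
Product: 2 1,2:5,6-di-O-isopropylidene-3-O-(2-naphthylmethyl)-α-D-glucofuranose
Conditions: NaH, 2-(bromomethyl)naphthalene, DMF, 0 °C → rt
Reagents that add atoms: 2-(bromomethyl)naphthalene, BrCc1ccc2ccccc2c1
Why: Williamson ether synthesis on the only free hydroxyl of 1; the ether marks the oxygen that becomes O3, blocks five-membered lactone formation in step 4 and can later be removed oxidatively beside an alkene.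

Step 2
Reactants: 2 1,2:5,6-di-O-isopropylidene-3-O-(2-naphthylmethyl)-α-D-glucofuranose
Product: 3 3-O-(2-naphthylmethyl)-D-glucopyranose (anomeric mixture)
Conditions: sulfonic acid resin (H+ form), H2O–1,4-dioxane, 75 °C
Reagents that add atoms: none
Why: Acid-catalysed acetal hydrolysis removes both isopropylidene groups and the sugar re-closes to the pyranose hemiacetal; the naphthylmethyl ether behaves like a benzyl ether toward aqueous acid and should stay, and no carbinol stereocentre is touched.

Step 3
Reactants: 3 3-O-(2-naphthylmethyl)-D-glucopyranose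
Product: 4 1,2-dideoxy-4-O-(2-naphthylmethyl)-D-gluco-hept-1-ynitol
Conditions: dimethyl (1-diazo-2-oxopropyl)phosphonate (excess, in portions), K2CO3, MeOH, rt → 45 °C
Reagents that add atoms: dimethyl (1-diazo-2-oxopropyl)phosphonate (Ohira–Bestmann reagent), CC(=O)C(=[N+]=[N-])P(=O)(OC)OC
Why: Ohira–Bestmann variant of the Seyferth–Gilbert homologation, a reaction type known on sugar hemiacetals: the diazomethylphosphonate anion olefinates the open-chain aldehyde, and loss of N2 with a 1,2-hydride shift gives the terminal alkyne with C6 as the new carbon. Homologation and base-induced enolisation both start from the same small share of open-chain aldehyde, so their ratio depends on reagent concentration and not on the ring–chain equilibrium, which is why the reagent is kept in excess; C4 should keep its configuration.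

Step 4
Reactants: 4 1,2-dideoxy-4-O-(2-naphthylmethyl)-D-gluco-hept-1-ynitol
Product: 6 6,7-dideoxy-4-O-(2-naphthylmethyl)-L-gulo-hept-6-ynono-1,5-lactone, via heptynopyranose lactol 5 (not isolated)
Conditions: TEMPO (cat.), PhI(OAc)2 (2.3 equiv), CH2Cl2, rt
Reagents that add atoms: none
Why: TEMPO/PhI(OAc)2 oxidative lactonisation of a 1,5-diol: the oxoammonium salt takes the unhindered primary alcohol (C7) first, the aldehyde is trapped by the C4 hydroxyl as the six-membered lactol 5, and 5 is oxidised on to 6. The five-membered alternative is closed because O3 is etherified, so the δ-lactone is the only lactone that can form.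

Step 5
Reactants: 6 6,7-dideoxy-4-O-(2-naphthylmethyl)-L-gulo-hept-6-ynono-1,5-lactone
Product: 7 6,7-dideoxy-2,3-bis-O-(methoxymethyl)-4-O-(2-naphthylmethyl)-L-gulo-hept-6-ynono-1,5-lactone
Conditions: MOMCl, iPr2NEt, Bu4NI (cat.), CH2Cl2, 0 °C → reflux
Reagents that add atoms: chloromethyl methyl ether, COCCl
Why: Acetal-type O-alkylation under amine base, mild enough for an α-hydroxy lactone; two separate, non-migrating groups are chosen for O1/O2 because a small bridging ring could not follow the torsion that the boat array of step 7 imposes on a trans-diol product. Any epimerisation at C1 is harmless since C1 is planarised in step 7.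

Step 6
Reactants: 7 6,7-dideoxy-2,3-bis-O-(methoxymethyl)-4-O-(2-naphthylmethyl)-L-gulo-hept-6-ynono-1,5-lactone
Product: 8 (E)-6,7-dideoxy-2,3-bis-O-(methoxymethyl)-4-O-(2-naphthylmethyl)-7-(4,4,5,5-tetramethyl-1,3,2-dioxaborolan-2-yl)-L-gulo-hept-6-enono-1,5-lactone
Conditions: pinacolborane (1.5 equiv), dicyclohexylborane (10 mol %), THF, rt
Reagents that add atoms: pinacolborane, CC1(C)OBOC1(C)C
Why: Dicyclohexylborane-catalysed hydroboration of a terminal alkyne: syn addition with boron on the terminal carbon should give the E alkenylboronate only, and this geometry is the element that later fixes C6.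

Step 7
Reactants: 8 (E)-6,7-dideoxy-2,3-bis-O-(methoxymethyl)-4-O-(2-naphthylmethyl)-7-(4,4,5,5-tetramethyl-1,3,2-dioxaborolan-2-yl)-L-gulo-hept-6-enono-1,5-lactone
Product: 10 trimethylsilyl 1,2-bis(methoxymethoxy)-3-(2-naphthylmethoxy)-6-(4,4,5,5-tetramethyl-1,3,2-dioxaborolan-2-yl)cyclohex-4-ene-1-carboxylate (O1/O3 on one face; C7/O2/B on the other; used crude), via trimethylsilyl ketene acetal 9 (not isolated)
Conditions: TMSCl/Et3N (premixed, excess), THF, −100 °C, then LiN(iPr)2 (1.5 equiv) dropwise (internal quench); −100 °C → rt; solvent changed to toluene, 80–100 °C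
Reagents that add atoms: chlorotrimethylsilane, C[Si](C)(C)Cl
Why: Ireland–Claisen rearrangement in its ring-contracting form: LiN(iPr)2 removes H1 of 8 in the presence of TMSCl, the enolate is O-silylated at once to 9, and on warming 9 undergoes a concerted, suprafacial [3,3] shift that breaks O–C4, forms C1–C6 and moves the alkene to C4=C5. The closest known reaction types are the rearrangement of silyl ketene acetals of 6-alkenyl δ-lactones to cyclohex-3-enecarboxylic acids, the thermal Claisen conversion of 5-vinyl glycals into carbasugar aldehydes, and [3,3] shifts of boron-substituted allylic esters. One ring is closed, the six-membered carbocycle, by the sigmatropic C1–C6 bond while the pyranone ring opens; since the two-atom bridge C2–C3 ties the termini C1 and C4, only a boat-like array shaped like bicyclo[2.2.2]octane can be reached and no chair competes. C1 is controlled by the sugar stereocentre C4 (glucose C-2), which is consumed: the borylvinyl arm can reach planar C1 only on its own face of the pyranone, the face opposite to O2, so the new bond forms anti to O2 and in the new ring C7 is cis and O1 trans to O2. C6 is controlled by the alkene geometry: in the boat array the E position points away from the C2–C3 bridge and becomes the ring position trans to O1 and cis to C7, whereas the Z position points onto C2, so that only E-configured 8 fits and it delivers the required C6. The step needs O-silylation to outrun β-elimination of the C2 methoxymethoxy group, which the internal quench at −100 °C should secure, and it needs the base to spare boron, for which the use of LiN(iPr)2 beside pinacol boronates in their in situ homologation with CH2Cl2 is the model. Allylic 1,2-strain between the in-plane O1 substituent and O2 favours the conformer with O2 pseudo-axial, which is the one the boat needs. The carbonyl group set free is a silyl ester, which the new allylboronate cannot allylate, so 10 should survive until it is oxidised.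

Step 8
Reactants: 10 trimethylsilyl 1,2-bis(methoxymethoxy)-3-(2-naphthylmethoxy)-6-(4,4,5,5-tetramethyl-1,3,2-dioxaborolan-2-yl)cyclohex-4-ene-1-carboxylate
Product: 11 6-hydroxy-1,2-bis(methoxymethoxy)-3-(2-naphthylmethoxy)cyclohex-4-ene-1-carboxylic acid (O1/O3 on one face; C7/O2/O6 on the other)
Conditions: 30% aq H2O2, pH 7 phosphate buffer, THF, 0 °C → rt
Reagents that add atoms: hydrogen peroxide, OO
Why: Oxidation of a boronic ester: hydroperoxide adds to boron and C6 migrates from boron to oxygen with retention, so the configuration set in step 7 is kept; water cleaves the silyl ester in the same operation.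

Step 9
Reactants: 11 6-hydroxy-1,2-bis(methoxymethoxy)-3-(2-naphthylmethoxy)cyclohex-4-ene-1-carboxylic acid
Product: 12 1-(hydroxymethyl)-1,2-bis(methoxymethoxy)-3-(2-naphthylmethoxy)cyclohex-4-en-6-ol (target numbering)
Conditions: LiAlH4, THF, 0 °C → reflux; Fieser work-up
Reagents that add atoms: none
Why: Hydride reduction of a carboxylic acid to the primary alcohol; ethers, acetals and the isolated ring alkene are inert to LiAlH4, and no stereocentre is involved.

Step 10
Reactants: 12 1-(hydroxymethyl)-1,2-bis(methoxymethoxy)-3-(2-naphthylmethoxy)cyclohex-4-en-6-ol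
Product: 13 1-(hydroxymethyl)-1,2-bis(methoxymethoxy)cyclohex-4-ene-3,6-diol (target numbering)
Conditions: DDQ (1.5 equiv), CH2Cl2–pH 7 buffer (10:1), 0 °C → rt
Reagents that add atoms: none
Why: Oxidative cleavage of an electron-rich arylmethyl ether by DDQ (hydride abstraction, hydrolysis of the oxocarbenium ion); the alkene and the methoxymethyl acetals are not affected, and unactivated secondary allylic alcohols are oxidised much more slowly than the naphthylmethyl ether.

Step 11
Reactants: 13 1-(hydroxymethyl)-1,2-bis(methoxymethoxy)cyclohex-4-ene-3,6-diol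
Product: 14 [3,6-bis(benzoyloxy)-1,2-bis(methoxymethoxy)cyclohex-4-en-1-yl]methyl benzoate
Conditions: BzCl (5 equiv), pyridine, DMAP (cat.), 0 → 40 °C
Reagents that add atoms: benzoyl chloride, O=C(Cl)c1ccccc1
Why: DMAP-catalysed acylation of the three free hydroxyls (O3, O6, O7) in one operation; O1 and O2 are masked, so no regioselectivity is asked for.

Step 12
Reactants: 14 [3,6-bis(benzoyloxy)-1,2-bis(methoxymethoxy)cyclohex-4-en-1-yl]methyl benzoate
Product: 15 [(1R,2S,3R,6R)-3,6-bis(benzoyloxy)-1,2-dihydroxycyclohex-4-en-1-yl]methyl benzoate (CNP0128482.2)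
Conditions: TFA–H2O (9:1), CH2Cl2, 0 °C → rt
Reagents that add atoms: none
Why: Acid-catalysed acetal hydrolysis of both methoxymethyl ethers; benzoates do not migrate readily under acid, and the allylic benzoates are deactivated toward ionisation by the neighbouring oxygen substituents.

## Compound list

1 | 1,2:5,6-di-O-isopropylidene-α-D-glucofuranose | CC1(C)OC[C@@H](O1)[C@H]2O[C@@H]3OC(C)(C)O[C@@H]3[C@H]2O | starting material
2 | 1,2:5,6-di-O-isopropylidene-3-O-(2-naphthylmethyl)-α-D-glucofuranose | CC1(C)OC[C@@H](O1)[C@H]2O[C@@H]3OC(C)(C)O[C@@H]3[C@H]2OCc4ccc5ccccc5c4 | intermediate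
3 | 3-O-(2-naphthylmethyl)-D-glucopyranose (anomeric mixture) | OC[C@H]1OC(O)[C@H](O)[C@@H](OCc2ccc3ccccc3c2)[C@@H]1O | intermediate
4 | 1,2-dideoxy-4-O-(2-naphthylmethyl)-D-gluco-hept-1-ynitol | C#C[C@H](O)[C@@H](OCc1ccc2ccccc2c1)[C@H](O)[C@H](O)CO | intermediate
5 | 6,7-dideoxy-4-O-(2-naphthylmethyl)-L-gulo-hept-6-ynopyranose (lactol, not isolated) | C#C[C@@H]1OC(O)[C@@H](O)[C@@H](O)[C@@H]1OCc2ccc3ccccc3c2 | intermediate
6 | 6,7-dideoxy-4-O-(2-naphthylmethyl)-L-gulo-hept-6-ynono-1,5-lactone | C#C[C@@H]1OC(=O)[C@@H](O)[C@@H](O)[C@@H]1OCc2ccc3ccccc3c2 | intermediate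
7 | 6,7-dideoxy-2,3-bis-O-(methoxymethyl)-4-O-(2-naphthylmethyl)-L-gulo-hept-6-ynono-1,5-lactone | C#C[C@@H]1OC(=O)[C@@H](OCOC)[C@@H](OCOC)[C@@H]1OCc2ccc3ccccc3c2 | intermediate
8 | (E)-7-(pinacolatoboryl) hept-6-enono-1,5-lactone derived from 7 | CC1(C)OB(OC1(C)C)/C=C/[C@@H]2OC(=O)[C@@H](OCOC)[C@@H](OCOC)[C@@H]2OCc3ccc4ccccc4c3 | intermediate
9 | trimethylsilyl ketene acetal of 8 (not isolated) | CC1(C)OB(OC1(C)C)/C=C/[C@@H]2OC(O[Si](C)(C)C)=C(OCOC)[C@@H](OCOC)[C@@H]2OCc3ccc4ccccc4c3 | intermediate
10 | trimethylsilyl 1,2-bis(methoxymethoxy)-3-(2-naphthylmethoxy)-6-(pinacolatoboryl)cyclohex-4-ene-1-carboxylate | C[Si](C)(C)OC(=O)[C@@]1(OCOC)[C@@H](OCOC)[C@H](OCc2ccc3ccccc3c2)C=C[C@H]1B4OC(C)(C)C(C)(C)O4 | intermediate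
11 | 6-hydroxy-1,2-bis(methoxymethoxy)-3-(2-naphthylmethoxy)cyclohex-4-ene-1-carboxylic acid | OC(=O)[C@@]1(OCOC)[C@@H](OCOC)[C@H](OCc2ccc3ccccc3c2)C=C[C@H]1O | intermediate
12 | 1-(hydroxymethyl)-1,2-bis(methoxymethoxy)-3-(2-naphthylmethoxy)cyclohex-4-en-6-ol | OC[C@@]1(OCOC)[C@@H](OCOC)[C@H](OCc2ccc3ccccc3c2)C=C[C@H]1O | intermediate
13 | 1-(hydroxymethyl)-1,2-bis(methoxymethoxy)cyclohex-4-ene-3,6-diol | OC[C@@]1(OCOC)[C@@H](OCOC)[C@H](O)C=C[C@H]1O | intermediate
14 | [3,6-bis(benzoyloxy)-1,2-bis(methoxymethoxy)cyclohex-4-en-1-yl]methyl benzoate | O=C(OC[C@@]1(OCOC)[C@@H](OCOC)[C@H](OC(=O)c2ccccc2)C=C[C@H]1OC(=O)c3ccccc3)c4ccccc4 | intermediate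
15 | [(1R,2S,3R,6R)-3,6-bis(benzoyloxy)-1,2-dihydroxycyclohex-4-en-1-yl]methyl benzoate | O=C(OC[C@]1(O)[C@H](OC(=O)c2ccccc2)C=C[C@@H](OC(=O)c2ccccc2)[C@@H]1O)c1ccccc1 | target

## Step count and least certain steps

Total step count: 12. Longest linear sequence: 12 (fully linear from 1).

**Step 7 (key step).**
- Most likely failure: loss of material caused by boron. Reversible attack of the amide base or of the enolate oxygen on the boronate slows O-silylation, which gives β-elimination of the C2 substituent time to compete. The boat array may also need a temperature at which the allylboronate begins a 1,3-borotropic shift.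
- Fallback: boron is removed before the rearrangement, and C6 enters with its oxygen already in place. Setting out from 8, a Chan–Evans–Lam-type coupling with 2-naphthylmethanol (Cu(OAc)2, Et3N, air, CH2Cl2) keeps the alkene geometry and would give the (E)-enol ether lactone F1. LiN(iPr)2/TMSCl would give the silyl ketene acetal F2, whose 6-alkoxy donor should speed up the same boat rearrangement to the silyl ester F3. LiAlH4 would reduce F3 directly to the primary alcohol F4. DDQ would then remove both naphthylmethyl groups, which comes back to the route at 13.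

**Step 3.**
- Most likely failure: base-induced enolisation of the open-chain aldehyde. This would epimerise C4, which would reverse the face of the key step, or expel the β-naphthylmethoxy group. It can compete because so little open-chain form is present and the reaction is slow.
- Fallback: olefination without base. Setting out from 3, Ramirez-type dibromo-olefination with (dibromomethyl)triphenylphosphonium bromide and Zn in refluxing dioxane is a reaction type known on unprotected aldoses and would give the 1,1-dibromoalkene tetraol F5. Excess n-BuLi in THF (second stage of the Corey–Fuchs sequence, with the hydroxyls carried as lithium alkoxides) would convert F5 into the alkyne, which comes back to the route at 4.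

**Step 4.**
- Most likely failure: loss of chemoselectivity. This means oxidation of the propargylic C4 alcohol before the lactol forms, or glycol cleavage of the C1/C7 or C1/C2 diol by PhI(OAc)2.
- Fallback: C7 is oxidised while C4–OH is still masked. Setting out from 2, selective hydrolysis of the terminal acetonide (aq AcOH) would give the 5,6-diol F6. TEMPO/PhI(OAc)2 in CH2Cl2–H2O would give the furanuronic acid F7, and aqueous acid would free the glucuronic acid hemiacetal F8. Ohira–Bestmann homologation would give the alkynyl hydroxy acid F9. On acidification F9 can lactonise only through the C4 hydroxyl, which comes back to the route at 6.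

**Step 10.**
- Most likely failure: over-oxidation of the free allylic alcohols at C6 and C3 to enones by DDQ during the slower cleavage of the naphthylmethyl ether.
- Fallback: the allylic alcohol is capped first. Setting out from 12, benzoylation would give the 6,7-dibenzoate F10. DDQ would then free only O3, giving the mono-alcohol F11, and a second benzoylation comes back to the route at 14.

## Further compounds

F1 | step 7 | (E)-7-(2-naphthylmethoxy) hept-6-enono-1,5-lactone (enol ether analogue of 8) | C(c1ccc2ccccc2c1)O/C=C/[C@@H]3OC(=O)[C@@H](OCOC)[C@@H](OCOC)[C@@H]3OCc4ccc5ccccc5c4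
F2 | step 7 | trimethylsilyl ketene acetal of F1 | C(c1ccc2ccccc2c1)O/C=C/[C@@H]3OC(O[Si](C)(C)C)=C(OCOC)[C@@H](OCOC)[C@@H]3OCc4ccc5ccccc5c4
F3 | step 7 | trimethylsilyl 1,2-bis(methoxymethoxy)-3,6-bis(2-naphthylmethoxy)cyclohex-4-ene-1-carboxylate | C[Si](C)(C)OC(=O)[C@@]1(OCOC)[C@@H](OCOC)[C@H](OCc2ccc3ccccc3c2)C=C[C@H]1OCc4ccc5ccccc5c4
F4 | step 7 | [1,2-bis(methoxymethoxy)-3,6-bis(2-naphthylmethoxy)cyclohex-4-en-1-yl]methanol | OC[C@@]1(OCOC)[C@@H](OCOC)[C@H](OCc2ccc3ccccc3c2)C=C[C@H]1OCc4ccc5ccccc5c4
F5 | step 3 | 1,1-dibromo-1,2-dideoxy-4-O-(2-naphthylmethyl)-D-gluco-hept-1-enitol | BrC(Br)=C[C@H](O)[C@@H](OCc1ccc2ccccc2c1)[C@H](O)[C@H](O)CO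
F6 | step 4 | 1,2-O-isopropylidene-3-O-(2-naphthylmethyl)-α-D-glucofuranose | OC[C@@H](O)[C@H]1O[C@@H]2OC(C)(C)O[C@@H]2[C@H]1OCc3ccc4ccccc4c3
F7 | step 4 | 1,2-O-isopropylidene-3-O-(2-naphthylmethyl)-α-D-glucofuranuronic acid | OC(=O)[C@@H](O)[C@H]1O[C@@H]2OC(C)(C)O[C@@H]2[C@H]1OCc3ccc4ccccc4c3
F8 | step 4 | 3-O-(2-naphthylmethyl)-D-glucopyranuronic acid (anomeric mixture) | OC(=O)[C@H]1OC(O)[C@H](O)[C@@H](OCc2ccc3ccccc3c2)[C@@H]1O
F9 | step 4 | 6,7-dideoxy-4-O-(2-naphthylmethyl)-L-gulo-hept-6-ynonic acid | C#C[C@H](O)[C@@H](OCc1ccc2ccccc2c1)[C@H](O)[C@H](O)C(=O)O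
F10 | step 10 | [6-(benzoyloxy)-1,2-bis(methoxymethoxy)-3-(2-naphthylmethoxy)cyclohex-4-en-1-yl]methyl benzoate | O=C(OC[C@@]1(OCOC)[C@@H](OCOC)[C@H](OCc2ccc3ccccc3c2)C=C[C@H]1OC(=O)c4ccccc4)c5ccccc5
F11 | step 10 | [6-(benzoyloxy)-3-hydroxy-1,2-bis(methoxymethoxy)cyclohex-4-en-1-yl]methyl benzoate | O=C(OC[C@@]1(OCOC)[C@@H](OCOC)[C@H](O)C=C[C@H]1OC(=O)c2ccccc2)c3ccccc3
A1 | alternative 1 | 4-(benzoyloxymethyl)-4,5-dihydroxyocta-1,7-diene-3,6-diyl dibenzoate (configuration of 15) | C=C[C@@H](OC(=O)c1ccccc1)[C@@](O)(COC(=O)c1ccccc1)[C@@H](O)[C@H](OC(=O)c1ccccc1)C=C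
A2 | alternative 2 | all-trans-5,6-dihydroxycyclohex-2-ene-1,4-diyl dibenzoate (C2-symmetric) | O[C@H]1[C@H](OC(=O)c2ccccc2)C=C[C@@H](OC(=O)c2ccccc2)[C@@H]1O
A3 | alternative 2 | 5-hydroxy-6-oxocyclohex-2-ene-1,4-diyl dibenzoate | O=C1[C@H](OC(=O)c2ccccc2)C=C[C@@H](OC(=O)c2ccccc2)[C@@H]1O
A4 | alternative 2 | 8-hydroxy-1-oxaspiro[2.5]oct-5-ene-4,7-diyl dibenzoate | C1O[C@]12[C@H](OC(=O)c3ccccc3)C=C[C@@H](OC(=O)c3ccccc3)[C@@H]2O
A5 | alternative 3 | (anti-1,6:2,3-diepoxycyclohex-4-en-1-yl)methyl benzoate | O=C(OC[C@]12O[C@H]1C=C[C@@H]3O[C@H]23)c1ccccc1
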